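**Plan**

1. Atom numbers are those of the target: ring C1 (methyl-bearing oxirane carbon), C2 (C=O), C3 (CH–O-senecioyl), C4 (CH with the side chain), C5 (CH2), C6 (oxirane CH); side chain C1′–C7′ (C2′ on the ring, C3′ the acetoxy carbinol).
2. Retrosynthesis: the oxirane and the C2 ketone go back to a cyclohex-2-enol (C1=C6, carbinol at C2). The ring bond C5–C6 is cut to an acyclic primary iodide (C5) carrying an isopropenyl ketone (C2=O, C1, terminal CH2 = C6). C1–C2, C3–O and C4–C2′ are then cut back to furan-2(5H)-one, 2-propenyllithium and alkenylboronate 7.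
3. Forward: 7 (five steps) is added 1,4 to the furanone, the lactone is hydroxylated trans and opened, iodide and senecioate are installed (14), the ring is closed at C5–C6 to enone 15, then silyl/acetyl exchange, 1,2-reduction, hydroxyl-directed epoxidation and oxidation.
4. Enabling feature: in 14 the primary carbon C5 lies 1,6 to the unsubstituted β-carbon (future C6) of an α-methyl enone whose carbonyl (C2) is inside the ring to be formed. A C5 radical therefore closes 6-endo, and the tertiary α-keto radical at C1 can give up a hydrogen to restore the C1=C6 enone, the handle for C2, C1 and C6.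
5. Stereochemistry: C3′ from enzymatic resolution; C4 from the (R)-BINAP rhodium catalyst; C3 trans to C4 on the lactone; the temporary C2 carbinol by axial hydride delivery; C1 and C6 by epoxidation syn to that hydroxyl.

Key step: step 11

Assumption: Candida antarctica lipase B acylates the (S)-enantiomer of a 1-alkyn-3-ol faster (ethynyl in the medium pocket), so the (R)-alcohol is the one recovered in step 3.

**Route**

Step 1
Reactants: 1 4-methylpent-3-en-1-ol
Product: 2 4-methylpent-3-enal
Conditions: Dess–Martin periodinane, NaHCO3, CH2Cl2, 0 °C to rt; used as a cold solution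
Reagents that add atoms: none
Why: Dess–Martin oxidation under bicarbonate buffering stops at the aldehyde and is mild enough to leave the β,γ-double bond out of conjugation.

Step 2
Reactants: 2 4-methylpent-3-enal
Product: 3 rac-6-methylhept-5-en-1-yn-3-ol
Conditions: HC≡CMgBr, THF, −78 to 0 °C; then H2O
Reagents that add atoms: ethynylmagnesium bromide C#C[Mg]Br
Why: Grignard 1,2-addition to the aldehyde outruns enolization at low temperature and gives the racemic propargylic alcohol whose carbinol carbon becomes C3′.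

Step 3
Reactants: 3 rac-6-methylhept-5-en-1-yn-3-ol
Product: 4 (3R)-6-methylhept-5-en-1-yn-3-ol
Conditions: immobilized Candida antarctica lipase B, vinyl acetate, hexane, 30 °C, taken past half conversion; chromatography
Reagents that add atoms: none
Why: Lipase-catalysed kinetic resolution by irreversible transesterification should acylate the (S)-alcohol and leave the (R)-alcohol, which fixes the C3′ stereocenter.

Step 4
Reactants: 4 (3R)-6-methylhept-5-en-1-yn-3-ol
Product: 5 tert-butyl(dimethyl){[(3R)-6-methylhept-5-en-1-yn-3-yl]oxy}silane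
Conditions: TBSCl, imidazole, DMF, rt
Reagents that add atoms: tert-butyldimethylsilyl chloride CC(C)(C)[Si](C)(C)Cl
Why: Silyl ether formation gives a base-stable protecting group that is also a poor leaving group β to the carbon–metal bonds of the next steps.

Step 5
Reactants: 5 tert-butyl(dimethyl){[(3R)-6-methylhept-5-en-1-yn-3-yl]oxy}silane
Product: 7 tert-butyl(dimethyl){[(3R)-6-methyl-2-(4,4,5,5-tetramethyl-1,3,2-dioxaborolan-2-yl)hepta-1,5-dien-3-yl]oxy}silane, via alkenylalane 6 (not isolated)
Conditions: Ni(dppp)Cl2 (3 mol %), i-Bu2AlH, THF, 0 °C to rt; then MeOBpin, 0 °C to rt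
Reagents that add atoms: diisobutylaluminium hydride CC(C)C[AlH]CC(C)C; 2-methoxy-4,4,5,5-tetramethyl-1,3,2-dioxaborolane COB1OC(C)(C)C(C)(C)O1
Why: Nickel-catalysed α-selective hydroalumination of the terminal alkyne puts aluminium on the internal carbon, and aluminium-to-boron exchange then gives the 1,1-disubstituted alkenylboronate without touching C3′.

Step 6
Reactants: 7 tert-butyl(dimethyl){[(3R)-6-methyl-2-(4,4,5,5-tetramethyl-1,3,2-dioxaborolan-2-yl)hepta-1,5-dien-3-yl]oxy}silane; 8 furan-2(5H)-one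
Product: 9 (4R)-4-[(3R)-3-{[tert-butyl(dimethyl)silyl]oxy}-6-methylhepta-1,5-dien-2-yl]oxolan-2-one
Conditions: [Rh(cod)Cl]2 (2.5 mol %), (R)-BINAP (6 mol %), KOH (0.2 equiv), dioxane/H2O 10:1, 40 °C; 8 in threefold excess
Reagents that add atoms: none
Why: Hayashi–Miyaura reaction (rhodium-catalysed asymmetric 1,4-addition): the alkenylrhodium (R)-BINAP complex should insert the lactone double bond on the face that gives the (4R) centre, the same sense in which (R)-BINAP gives (R)-3-substituted cyclohexanones, and water protonates the rhodium enolate.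

Step 7
Reactants: 9 (4R)-4-[(3R)-3-{[tert-butyl(dimethyl)silyl]oxy}-6-methylhepta-1,5-dien-2-yl]oxolan-2-one
Product: 11 (3S,4R)-4-[(3R)-3-{[tert-butyl(dimethyl)silyl]oxy}-6-methylhepta-1,5-dien-2-yl]-3-hydroxyoxolan-2-one, via sodium enolate 10 (not isolated)
Conditions: NaN(SiMe3)2, THF, −78 °C; then 3-phenyl-2-(phenylsulfonyl)oxaziridine, −78 °C; AcOH
Reagents that add atoms: sodium bis(trimethylsilyl)amide C[Si](C)(C)[N-][Si](C)(C)C.[Na+]; 3-phenyl-2-(phenylsulfonyl)oxaziridine O=S(=O)(c1ccccc1)N1OC1c1ccccc1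
Why: Enolate hydroxylation with an N-sulfonyloxaziridine (Davis oxidation) delivers oxygen on the face opposite to the bulky C4 substituent and so sets the 3,4-trans (3S) carbinol by substrate control.

Step 8
Reactants: 11 (3S,4R)-4-[(3R)-3-{[tert-butyl(dimethyl)silyl]oxy}-6-methylhepta-1,5-dien-2-yl]-3-hydroxyoxolan-2-one
Product: 12 (4S,5R,7R)-7-{[tert-butyl(dimethyl)silyl]oxy}-4-hydroxy-5-(hydroxymethyl)-2,10-dimethyl-6-methylideneundeca-1,9-dien-3-one
Conditions: CH2=C(CH3)Li (2.5 equiv; made from 2-bromopropene and t-BuLi, Et2O, −78 °C), THF, −78 °C; AcOH at −78 °C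
Reagents that add atoms: 2-propenyllithium [Li]C(C)=C
Why: Organolithium mono-addition to a lactone: one equivalent deprotonates the hydroxyl, the next adds to the carbonyl, and the lithium lactolate should survive at −78 °C until protonation releases the γ-hydroxy isopropenyl ketone with both stereocenters intact.

Step 9
Reactants: 12 (4S,5R,7R)-7-{[tert-butyl(dimethyl)silyl]oxy}-4-hydroxy-5-(hydroxymethyl)-2,10-dimethyl-6-methylideneundeca-1,9-dien-3-one
Product: 13 (4S,5S,7R)-7-{[tert-butyl(dimethyl)silyl]oxy}-4-hydroxy-5-(iodomethyl)-2,10-dimethyl-6-methylideneundeca-1,9-dien-3-one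
Conditions: I2, PPh3, imidazole, CH2Cl2, 0 °C
Reagents that add atoms: iodine II
Why: Appel-type iodination (Garegg–Samuelsson conditions) is selective for the primary hydroxyl over the hindered secondary ketol hydroxyl.

Step 10
Reactants: 13 (4S,5S,7R)-7-{[tert-butyl(dimethyl)silyl]oxy}-4-hydroxy-5-(iodomethyl)-2,10-dimethyl-6-methylideneundeca-1,9-dien-3-one
Product: 14 (4S,5S,7R)-7-{[tert-butyl(dimethyl)silyl]oxy}-5-(iodomethyl)-2,10-dimethyl-6-methylidene-3-oxoundeca-1,9-dien-4-yl 3-methylbut-2-enoate
Conditions: 3-methylbut-2-enoic acid, DCC, DMAP (cat.), CH2Cl2, 0 °C to rt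
Reagents that add atoms: 3-methylbut-2-enoic acid CC(C)=CC(=O)O
Why: Steglich esterification acylates the remaining secondary hydroxyl under conditions too mild to epimerize the α-acyloxy ketone.

Step 11
Reactants: 14 (4S,5S,7R)-7-{[tert-butyl(dimethyl)silyl]oxy}-5-(iodomethyl)-2,10-dimethyl-6-methylidene-3-oxoundeca-1,9-dien-4-yl 3-methylbut-2-enoate
Product: 15 (1S,6S)-6-[(3R)-3-{[tert-butyl(dimethyl)silyl]oxy}-6-methylhepta-1,5-dien-2-yl]-3-methyl-2-oxocyclohex-3-en-1-yl 3-methylbut-2-enoate
Conditions: Co(dmgH)2(py)(SnPh3) (15 mol %), i-Pr2NEt, MeCN, blue LEDs, rt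
Reagents that add atoms: none
Why: Proposed new method: monovalent cobalt, formed from the stannyl cobaloxime under light and amine, takes up the primary iodide, blue light homolyses the weak cobalt–carbon bond, and the nucleophilic C5 radical adds to the unsubstituted terminal carbon (future C6) of the isopropenyl ketone. The closest known reaction types are the light-driven cobaloxime-catalysed Heck-type cyclization of alkyl iodides onto alkenes, tin-hydride 6-endo radical closures onto α-substituted enones and cobaloxime chain transfer to methacrylate radicals, so known elementary steps are joined in a new substrate class (enone acceptor, endo mode). The cyclohexane ring closes in the 6-endo-trig mode, favoured because the carbonyl lies inside the forming ring, the attacked carbon is the electron-poor unsubstituted β-carbon, and the competing 5-exo attack would hit the fully substituted α-carbon. No stereocenter is created (C5 and C6 become CH2 and sp2 CH), and the centres at C3 and C4 are untouched, both substituents being equatorial in the chair-like transition state. The tertiary α-keto radical at C1 should give a hydrogen atom from the ring CH2 (C6) to divalent cobalt, which restores the conjugated C1=C6 enone, and the amine turns the cobalt hydride back into monovalent cobalt. The step needs chemoselectivity for the enone over the prenyl, methylidene and senecioate double bonds (secured by polarity matching of the alkyl radical with the most electron-poor unhindered carbon) and hydrogen loss toward the ring and not the methyl group (favoured by the higher substitution of the endocyclic enone and by reversible hydrogen return from the cobalt hydride to any α-methylene isomer).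

Step 12
Reactants: 15 (1S,6S)-6-[(3R)-3-{[tert-butyl(dimethyl)silyl]oxy}-6-methylhepta-1,5-dien-2-yl]-3-methyl-2-oxocyclohex-3-en-1-yl 3-methylbut-2-enoate
Product: 16 (1S,6S)-6-[(3R)-3-hydroxy-6-methylhepta-1,5-dien-2-yl]-3-methyl-2-oxocyclohex-3-en-1-yl 3-methylbut-2-enoate
Conditions: HF·pyridine, pyridine/THF, 0 °C to rt
Reagents that add atoms: none
Why: Fluoride-mediated desilylation under buffered conditions frees the allylic C3′ carbinol and leaves the enone and the senecioate untouched.

Step 13
Reactants: 16 (1S,6S)-6-[(3R)-3-hydroxy-6-methylhepta-1,5-dien-2-yl]-3-methyl-2-oxocyclohex-3-en-1-yl 3-methylbut-2-enoate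
Product: 17 (1S,6S)-6-[(3R)-3-(acetyloxy)-6-methylhepta-1,5-dien-2-yl]-3-methyl-2-oxocyclohex-3-en-1-yl 3-methylbut-2-enoate
Conditions: Ac2O, pyridine, DMAP (cat.), CH2Cl2, 0 °C
Reagents that add atoms: acetic anhydride CC(=O)OC(C)=O
Why: DMAP-catalysed acetylation of the only free hydroxyl installs the acetate with retention at C3′.

Step 14
Reactants: 17 (1S,6S)-6-[(3R)-3-(acetyloxy)-6-methylhepta-1,5-dien-2-yl]-3-methyl-2-oxocyclohex-3-en-1-yl 3-methylbut-2-enoate
Product: 18 (1S,2S,6S)-6-[(3R)-3-(acetyloxy)-6-methylhepta-1,5-dien-2-yl]-2-hydroxy-3-methylcyclohex-3-en-1-yl 3-methylbut-2-enoate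
Conditions: NaBH4, CeCl3·7H2O, MeOH, −78 °C
Reagents that add atoms: none
Why: Luche reduction: cerium-assisted 1,2-hydride delivery along the axial trajectory should give the equatorial carbinol at C2 (target numbering), cis to the side chain and trans to the ester, as in the reduction of carvone to cis-carveol.

Step 15
Reactants: 18 (1S,2S,6S)-6-[(3R)-3-(acetyloxy)-6-methylhepta-1,5-dien-2-yl]-2-hydroxy-3-methylcyclohex-3-en-1-yl 3-methylbut-2-enoate
Product: 19 (1R,2R,3S,4S,6S)-4-[(3R)-3-(acetyloxy)-6-methylhepta-1,5-dien-2-yl]-2-hydroxy-1-methyl-7-oxabicyclo[4.1.0]heptan-3-yl 3-methylbut-2-enoate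
Conditions: VO(acac)2 (5 mol %), t-BuOOH (decane solution), CH2Cl2, 0 °C
Reagents that add atoms: tert-butyl hydroperoxide CC(C)(C)OO
Why: Vanadium-catalysed hydroxyl-directed epoxidation delivers the peroxide oxygen to the C1=C6 double bond from the face of the C2 hydroxyl, which sets C1 and C6 with the oxirane cis to the side chain and trans to the ester, while the isolated and the electron-poor alkenes should react far more slowly.

Step 16
Reactants: 19 (1R,2R,3S,4S,6S)-4-[(3R)-3-(acetyloxy)-6-methylhepta-1,5-dien-2-yl]-2-hydroxy-1-methyl-7-oxabicyclo[4.1.0]heptan-3-yl 3-methylbut-2-enoate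
Product: 20 (1S,3S,4S,6S)-4-[(3R)-3-(acetyloxy)-6-methylhepta-1,5-dien-2-yl]-1-methyl-2-oxo-7-oxabicyclo[4.1.0]heptan-3-yl 3-methylbut-2-enoate
Conditions: Dess–Martin periodinane, NaHCO3, CH2Cl2, 0 °C to rt
Reagents that add atoms: none
Why: Dess–Martin oxidation turns the epoxy alcohol into the α,β-epoxy ketone without opening the oxirane or epimerizing C3.

**Compound list**

1 | 4-methylpent-3-en-1-ol | CC(C)=CCCO | starting material
2 | 4-methylpent-3-enal | CC(C)=CCC=O | intermediate
3 | rac-6-methylhept-5-en-1-yn-3-ol | C#CC(O)CC=C(C)C | intermediate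
4 | (3R)-6-methylhept-5-en-1-yn-3-ol | C#C[C@@H](CC=C(C)C)O | intermediate
5 | tert-butyl(dimethyl){[(3R)-6-methylhept-5-en-1-yn-3-yl]oxy}silane | C#C[C@@H](CC=C(C)C)O[Si](C)(C)C(C)(C)C | intermediate
6 | [(3R)-3-{[tert-butyl(dimethyl)silyl]oxy}-6-methylhepta-1,5-dien-2-yl]bis(2-methylpropyl)alumane | C=C([Al](CC(C)C)CC(C)C)[C@@H](CC=C(C)C)O[Si](C)(C)C(C)(C)C | intermediate (not isolated)
7 | tert-butyl(dimethyl){[(3R)-6-methyl-2-(4,4,5,5-tetramethyl-1,3,2-dioxaborolan-2-yl)hepta-1,5-dien-3-yl]oxy}silane | C=C(B1OC(C)(C)C(C)(C)O1)[C@@H](CC=C(C)C)O[Si](C)(C)C(C)(C)C | intermediate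
8 | furan-2(5H)-one | O=C1OCC=C1 | starting material
9 | (4R)-4-[(3R)-3-{[tert-butyl(dimethyl)silyl]oxy}-6-methylhepta-1,5-dien-2-yl]oxolan-2-one | C=C([C@@H](CC=C(C)C)O[Si](C)(C)C(C)(C)C)[C@@H]1COC(=O)C1 | intermediate
10 | sodium (4R)-4-[(3R)-3-{[tert-butyl(dimethyl)silyl]oxy}-6-methylhepta-1,5-dien-2-yl]-4,5-dihydrofuran-2-olate | C=C([C@@H](CC=C(C)C)O[Si](C)(C)C(C)(C)C)[C@@H]1COC([O-])=C1.[Na+] | intermediate (not isolated)
11 | (3S,4R)-4-[(3R)-3-{[tert-butyl(dimethyl)silyl]oxy}-6-methylhepta-1,5-dien-2-yl]-3-hydroxyoxolan-2-one | C=C([C@@H](CC=C(C)C)O[Si](C)(C)C(C)(C)C)[C@@H]1COC(=O)[C@H]1O | intermediate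
12 | (4S,5R,7R)-7-{[tert-butyl(dimethyl)silyl]oxy}-4-hydroxy-5-(hydroxymethyl)-2,10-dimethyl-6-methylideneundeca-1,9-dien-3-one | C=C([C@@H](CC=C(C)C)O[Si](C)(C)C(C)(C)C)[C@@H]([C@H](O)C(=O)C(C)=C)CO | intermediate
13 | (4S,5S,7R)-7-{[tert-butyl(dimethyl)silyl]oxy}-4-hydroxy-5-(iodomethyl)-2,10-dimethyl-6-methylideneundeca-1,9-dien-3-one | C=C([C@@H](CC=C(C)C)O[Si](C)(C)C(C)(C)C)[C@@H]([C@H](O)C(=O)C(C)=C)CI | intermediate
14 | (4S,5S,7R)-7-{[tert-butyl(dimethyl)silyl]oxy}-5-(iodomethyl)-2,10-dimethyl-6-methylidene-3-oxoundeca-1,9-dien-4-yl 3-methylbut-2-enoate | C=C([C@@H](CC=C(C)C)O[Si](C)(C)C(C)(C)C)[C@@H]([C@H](OC(=O)C=C(C)C)C(=O)C(C)=C)CI | intermediate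
15 | (1S,6S)-6-[(3R)-3-{[tert-butyl(dimethyl)silyl]oxy}-6-methylhepta-1,5-dien-2-yl]-3-methyl-2-oxocyclohex-3-en-1-yl 3-methylbut-2-enoate | C=C([C@@H](CC=C(C)C)O[Si](C)(C)C(C)(C)C)[C@@H]1CC=C(C)C(=O)[C@H]1OC(=O)C=C(C)C | intermediate
16 | (1S,6S)-6-[(3R)-3-hydroxy-6-methylhepta-1,5-dien-2-yl]-3-methyl-2-oxocyclohex-3-en-1-yl 3-methylbut-2-enoate | C=C([C@@H](CC=C(C)C)O)[C@@H]1CC=C(C)C(=O)[C@H]1OC(=O)C=C(C)C | intermediate
17 | (1S,6S)-6-[(3R)-3-(acetyloxy)-6-methylhepta-1,5-dien-2-yl]-3-methyl-2-oxocyclohex-3-en-1-yl 3-methylbut-2-enoate | C=C([C@@H](CC=C(C)C)OC(C)=O)[C@@H]1CC=C(C)C(=O)[C@H]1OC(=O)C=C(C)C | intermediate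
18 | (1S,2S,6S)-6-[(3R)-3-(acetyloxy)-6-methylhepta-1,5-dien-2-yl]-2-hydroxy-3-methylcyclohex-3-en-1-yl 3-methylbut-2-enoate | C=C([C@@H](CC=C(C)C)OC(C)=O)[C@@H]1CC=C(C)[C@H](O)[C@H]1OC(=O)C=C(C)C | intermediate
19 | (1R,2R,3S,4S,6S)-4-[(3R)-3-(acetyloxy)-6-methylhepta-1,5-dien-2-yl]-2-hydroxy-1-methyl-7-oxabicyclo[4.1.0]heptan-3-yl 3-methylbut-2-enoate | C=C([C@@H](CC=C(C)C)OC(C)=O)[C@@H]1C[C@@H]2O[C@]2(C)[C@H](O)[C@H]1OC(=O)C=C(C)C | intermediate
20 | (1S,3S,4S,6S)-4-[(3R)-3-(acetyloxy)-6-methylhepta-1,5-dien-2-yl]-1-methyl-2-oxo-7-oxabicyclo[4.1.0]heptan-3-yl 3-methylbut-2-enoate | C=C([C@@H](CC=C(C)C)OC(C)=O)[C@@H]1C[C@@H]2O[C@]2(C)C(=O)[C@H]1OC(=O)C=C(C)C | target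

**Count and risks**

Total step count: 16. Longest linear sequence: 16 (1 to 20; furan-2(5H)-one 8 enters at step 6).

Step 11. The radical may be reduced before it loses hydrogen, hydrogen may be lost from the methyl group so that the exocyclic alkene forms, or the β-branched iodide may be taken up too slowly by cobalt. The fallback sets out from 14 and uses two known reaction types. Nickel-catalysed reductive conjugate addition of an alkyl halide to an enone with chlorosilane trapping, run intramolecularly (NiCl2(dme), 4,4′,4″-tri-tert-butyl-2,2′:6′,2″-terpyridine, Mn, Et3SiCl, DMF, rt), should give the triethylsilyl enol ether F1, in which the enol double bond is fixed between C2 and C1. Saegusa–Ito oxidation (Pd(OAc)2, MeCN, rt) then gives enone 15, where the route is rejoined.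

Step 6. The hindered α-branched alkenylboronate may transmetalate slowly, so that protodeboronation, β-silyloxy elimination from the alkenylrhodium or base hydrolysis of the lactone take over. The fallback sets out from alkyne 5. Hydroalumination as in step 5 and quenching of alane 6 with iodine instead of the borane should give alkenyl iodide F2. Iodine–magnesium exchange (i-PrMgCl·LiCl, THF, −20 °C) gives alkenylmagnesium chloride F3, and copper-mediated 1,4-addition to 8 (CuBr·SMe2, THF, −78 °C) should give lactone 9 together with its C4 epimer F4. Because C3′ is already fixed the two are diastereomers and are separated by chromatography; the route is rejoined at 9.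

Step 8. A second addition to the ketone may occur once the lactolate collapses, or addition to the alkoxide-bearing lactone may be slow, with base-induced ketol isomerization on warming. The fallback sets out from 11. Aminolysis with MeNH(OMe)·HCl and i-PrMgCl (THF, −20 °C) gives Weinreb amide F5, and 2-propenylmagnesium bromide (THF, 0 °C) converts it through the stable chelate into 12, where the route is rejoined.

Further compounds
F1 | step 11 | (1S,6S)-6-[(3R)-3-{[tert-butyl(dimethyl)silyl]oxy}-6-methylhepta-1,5-dien-2-yl]-3-methyl-2-[(triethylsilyl)oxy]cyclohex-2-en-1-yl 3-methylbut-2-enoate | C=C([C@@H](CC=C(C)C)O[Si](C)(C)C(C)(C)C)[C@@H]1CCC(C)=C(O[Si](CC)(CC)CC)[C@H]1OC(=O)C=C(C)C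
F2 | step 6 | tert-butyl{[(3R)-2-iodo-6-methylhepta-1,5-dien-3-yl]oxy}dimethylsilane | C=C(I)[C@@H](CC=C(C)C)O[Si](C)(C)C(C)(C)C
F3 | step 6 | chloro[(3R)-3-{[tert-butyl(dimethyl)silyl]oxy}-6-methylhepta-1,5-dien-2-yl]magnesium | C=C([Mg]Cl)[C@@H](CC=C(C)C)O[Si](C)(C)C(C)(C)C
F4 | step 6 | (4S)-4-[(3R)-3-{[tert-butyl(dimethyl)silyl]oxy}-6-methylhepta-1,5-dien-2-yl]oxolan-2-one | C=C([C@@H](CC=C(C)C)O[Si](C)(C)C(C)(C)C)[C@H]1COC(=O)C1
F5 | step 8 | (2S,3R,5R)-5-{[tert-butyl(dimethyl)silyl]oxy}-2-hydroxy-3-(hydroxymethyl)-N-methoxy-N,8-dimethyl-4-methylidenenon-7-enamide | C=C([C@@H](CC=C(C)C)O[Si](C)(C)C(C)(C)C)[C@@H]([C@H](O)C(=O)N(C)OC)CO
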